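The runs were generated by integration on assumed constants.

At early times, product in both earlier runs climbs along a nearly straight line, and more solid reagent does not visibly raise it.

all flasks: starting material 10 mM; initiator 0.50 mM
- west: solid reagent 17 mM; run made earlier
- south-east: solid reagent 26 mM; run made earlier
- flask: solid reagent 12.0 mM; time 8.0 h

- west (time / h: product / %, starting material / %): 0.417: 0.8, 100.8; 0.667: 0.8, 99.2; 1.00: 1.4, 98.3; 2.00: 3.2, 97.4; 3.00: 5.4, 94.0; 5.00: 9.0, 91.1
- south-east (time / h: product / %, starting material / %): 0.833: 1.0, 99.1; 1.50: 2.6, 98.1; 2.50: 4.1, 96.5; 3.00: 4.9, 95.2; 4.00: 6.7, 92.7; 5.00: 8.9, 90.0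

(each reading ± 0.5 percentage points)

* product at 8.0 h, in percent of the starting material charged
* concentration of partner in solution at 8.0 h, in percent of saturation

At 5.00 h, the west run has 9.0 % of product and the south-east run 8.9 %, although the south-east run was charged with more solid reagent. Averaged, these readings mean a loss of 0.179 mM h⁻¹ of starting material. I call this steady loss per hour the drain.

I reckon with the fraction left and assume zero order in starting material, which these short runs do not prove. The fraction left is one minus drain times time divided by the starting charge. For the flask at 8.0 h, that leaves 85.7 % and makes 14.3 % of product, a little above the forecast.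

The forecast gives 13.8 % of product and 100 % of saturation, reasoning: “Rate independent of loading suggests that the solution is saturated with partner”.

The flask gives 14.6 % of product. Its partner in solution stands at 97.8 % of saturation. At 8.00 h, the flask still holds 61.8 % of its charge as undissolved solid reagent, with 3.13 mM of partner in solution. My reckoning with the drain gave 85.7 % of the starting material left, and the flask has 85 %.

    2 first chain carrier → ended chains A (k = 2.70 × 10⁷ M⁻¹ s⁻¹)
    2 second chain carrier → ended chains B (k = 2.00 × 10⁷ M⁻¹ s⁻¹)
    starting material + second chain carrier → by-product + first chain carrier (k = 11500 M⁻¹ s⁻¹)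
    initiator → 2 initiating radical (k = 5.09 × 10⁻⁴ h⁻¹)
    starting material + initiating radical → capped initiator + first chain carrier (k = 8.62 × 10⁵ M⁻¹ s⁻¹)
    solid reagent ⇌ partner, rate k6*(cs6 - [partner]) while solid is left; crystals form when [partner] > cs6 (solubility = 3.20 mM, k = 2.64 h⁻¹)
    partner + first chain carrier → product + second chain carrier (k = 10900 M⁻¹ s⁻¹)

For the neighbour flask left until 30 h, the drain gives 46.3 % of the starting material left. The computed neighbour has 45 % left, with 54.9 % of product.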